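How much target stands in Tuesday's flask at 6.0 min can be bracketed from that flask's own readings, and beside them one quotient of concentrations is worth keeping.

all flasks: catalyst 0.40 mM
- Tuesday's: substrate 0.40 M; reagent 0.20 M; temperature 25 °C; the very flask that is asked about, followed so far
- Friday's: substrate 0.60 M; reagent 0.20 M; temperature 10 °C; run made earlier
- flask: substrate 0.40 M; reagent 0.200 M; temperature 25 °C; time 6.0 min

- Tuesday's (time / min: target / %, substrate / %): 0.417: 27.2, 58.4; 1.33: 20.9, 57.0; 2.50: 18.3, 55.9; 4.00: 17.7, 56.3
- Friday's (time / min: target / %, substrate / %): 0.667: 20.9, 70.6; 1.33: 18.9, 70.1; 2.00: 16.9, 69.5; 3.00: 14.0, 69.5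

(each reading ± 0.5 percentage points)

- dawn: at 6.0 min take out 90% of the target then present, then wait 6.0 min
- summer: at 6.0 min add reagent, 50.0% of the amount charged, then wait 6.0 min
- winter: at 6.0 min add catalyst, 100% of the amount charged, then wait 6.0 min
- noon: change nothing and wait 6.0 min more
- dusk: at 6.0 min raise the temperature by 15 K, then wait 6.0 min

- target, in percent of the substrate first charged, at 6.0 min
- the option that brings most further target ("none" if no option brings more than 2 percentage points) (dawn / summer / winter / noon / dusk / none)
- target present, with what was taken out counted in, in percent of the substrate first charged, after winter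
- target present, with what was taken out counted in, in percent of the substrate first charged, after noon

- removed target is counted in
- the analysis behind the earlier runs scatters by 0.5 percentage points, standard deviation
- reactions considered so far: target + catalyst <-> isomer of the product B + catalyst; target + catalyst <-> isomer of the product A + catalyst; substrate + reagent <-> target; substrate + reagent <-> isomer of the product A
- additions bring no volume worth counting

In this flask substrate and reagent combine reversibly to target and to isomer of the product A, and the catalyst moves target on to the isomers. Each molecule of target or of either isomer has cost one reagent, so [reagent] is its charge minus the substrate consumed. The last reading then gives the resting quotient, [target]/([substrate][reagent]), 12.5 M⁻¹. The first reading gives 13.9 M⁻¹, although target then stood higher. Both are readings, and the [reagent] inside them is a difference, so they carry the scatter enlarged.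

From above, the charges bound target at 50.0% of the substrate charged, with reagent as the limiting reagent. The readings tighten this bound, since target stands lower at the last reading than at the first: my upper limit is the last reading plus two scatters, 18.7%. Between the first two readings target fell 6.3 percentage points in 0.913 min, and between the last two 0.6 points in 1.50 min. My lower limit carries that last slope straight on to 6.0 min and takes off two scatters, 15.9%.

The forecast stands inside this bracket, at 17.6%, with a range from 16.8% to 18.2%. It gives 17.6% after winter and 17.6% after noon, holding that “a catalyst cannot shift an equilibrium”, and it names dawn as the best option.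

    target + catalyst ⇌ isomer of the product B + catalyst, rate k1*[catalyst]*[target] forward; the back reaction follows from the equilibrium constant (K = 0.520, k = 7.55 M⁻¹ s⁻¹, Ea = 48.0 kJ mol⁻¹, ΔH = −61.0 kJ mol⁻¹)
    target + catalyst ⇌ isomer of the product A + catalyst, rate k2*[catalyst]*[target] forward; the back reaction follows from the equilibrium constant (k = 0.503 M⁻¹ s⁻¹, Ea = 48.0 kJ mol⁻¹)
    substrate + reagent ⇌ target (K = 13.2 M⁻¹, k = 0.502 M⁻¹ s⁻¹, Ea = 54.0 kJ mol⁻¹, ΔH = 3.00 kJ mol⁻¹)
    substrate + reagent ⇌ isomer of the product A (K = 12.8 M⁻¹, k = 0.178 M⁻¹ s⁻¹, Ea = 60.0 kJ mol⁻¹, ΔH = −21.0 kJ mol⁻¹)
    (constants at 25 °C)

The flask gives 17.8%, inside the bracket, then 17.7% after winter and 17.7% after noon, and dawn brings 10 points against 7.3 points for summer. A reagent charge of 0.141 M or 0.265 M moves that answer by 5 points, beyond the forecast's range. The quotient times this flask's [substrate][reagent] at 6.00 min gives 17.0% of target. In the neighbour charged with 0.10 M of substrate, 20.5% of the substrate and 60.2% of the reagent stand free at 6.00 min, so the same quotient gives 30.7%, and that flask holds 32.3%.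

(The runs were computed for substances that don't exist; the scatter is artificial.)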